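Isochromene numbering: ring A is the pyran (O2, C1, C3, C4, C4a, C8a), ring B the carbocycle (C4a–C8a). Ring B is cut at C5–C6 and C8–C8a into a 2-acyloxy-2-methylmalonyl unit (C6–C7–C8) and a 4-alkylidene-4H-pyran, whose ring oxygen O2 makes exocyclic C5 and ring carbon C8a nucleophilic. C7 is stereogenic only because its two carbonyl arms end on different carbons. A lactic-acid-derived malonyl unit with graded arms (acid chloride, thioester) therefore meets the graded nucleophile (C5 before C8a). One flask operation closes ring B by [3+3] double C-acylation. The precursor is a monocyclic, maltol-derived 4-(alkoxymethylidene)pyran.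

Key step: step 8

Assumption: 3 and 6 are taken as purchasable, and 10 and 19 are E/Z mixtures about C4a=C5, which is inconsequential because this bond rotates at the pyrylium stage and in the push–pull state.

Step 1
Reactants: 1 maltol (3-hydroxy-2-methyl-4H-pyran-4-one)
Product: 2 3-methoxy-2-methyl-4H-pyran-4-one
Conditions: MeI, K2CO3, acetone, reflux
Reagents that add atoms: iodomethane CI
Why: Williamson ether synthesis on the enolic 3-OH, the only acidic site, installs the future C4 methoxy group.

Step 2
Reactants: 2 3-methoxy-2-methyl-4H-pyran-4-one; 3 tert-butyl(2-iodoethoxy)dimethylsilane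
Product: 5 2-[3-(tert-butyldimethylsilyloxy)propyl]-3-methoxy-4H-pyran-4-one, via lithium dienolate 4 (not isolated)
Conditions: LiN(SiMe3)2, THF, −78 °C; then 3, DMPU, −78 → −20 °C
Reagents that add atoms: none
Why: Vinylogous deprotonation of the 2-methyl group gives a dienolate that should be alkylated at its exocyclic carbon by the primary iodide (SN2 lateral alkylation of a 2-methyl-4-pyranone), which completes the protected three-carbon side chain.

Step 3
Reactants: 5 2-[3-(tert-butyldimethylsilyloxy)propyl]-3-methoxy-4H-pyran-4-one; 6 tributyl[(methoxymethoxy)methyl]stannane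
Product: 10 2-[3-(tert-butyldimethylsilyloxy)propyl]-3-methoxy-4-[(methoxymethoxy)methylidene]-4H-pyran (E/Z mixture), via organolithium 7 (not isolated), via lithium carbinolate 8 (not isolated), via tertiary acetate 9 (not isolated)
Conditions: 6, n-BuLi, THF, −78 °C; then 5, −78 °C; then Ac2O, Et3N, −78 → 0 °C; filtration through basic alumina
Reagents that add atoms: none
Why: Tin–lithium exchange gives the α-alkoxy organolithium, which should add 1,2 to the pyranone carbonyl (lithium held between the 3-methoxy and carbonyl oxygens), and the acetylated doubly allylic alkoxide ionises to a pyrylium ion whose acidic 4-CH2 is deprotonated by Et3N (organometal addition to a 4-pyranone followed by anhydrobase formation).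

Step 4
Reactants: 11 (S)-lactic acid; 12 pivalaldehyde
Product: 13 (2S,5S)-2-tert-butyl-5-methyl-1,3-dioxolan-4-one (cis)
Conditions: cat. p-TsOH, pentane, reflux with azeotropic removal of water; crystallisation from pentane, −78 °C
Reagents that add atoms: none
Why: Acid-catalysed acetalisation under thermodynamic control should favour the cis isomer, so the lactic acid centre sets the new acetal centre C2 as S, and crystallisation should remove the trans isomer (first stage of self-regeneration of stereocentres).

Step 5
Reactants: 13 (2S,5S)-2-tert-butyl-5-methyl-1,3-dioxolan-4-one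
Product: 15 S-ethyl (2S,4S)-2-tert-butyl-4-methyl-5-oxo-1,3-dioxolane-4-carbothioate, via lithium enolate 14 (not isolated)
Conditions: LiN(iPr)2, THF, −78 °C; then EtSC(O)Cl, −78 °C
Reagents that add atoms: S-ethyl chlorothioformate CCSC(=O)Cl
Why: Claisen-type C-acylation of the planar ester enolate should occur on the face anti to the tert-butyl group, so the thioester carbon takes the place of H with retention and the acetal centre sets the quaternary centre that becomes C7.

Step 6
Reactants: 15 S-ethyl (2S,4S)-2-tert-butyl-4-methyl-5-oxo-1,3-dioxolane-4-carbothioate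
Product: 16 (2S)-3-(ethylsulfanyl)-2-hydroxy-2-methyl-3-oxopropanoic acid
Conditions: CF3CO2H, H2O, 40 °C
Reagents that add atoms: none
Why: Acid hydrolysis of the acylal releases volatile pivalaldehyde, spares the acid-stable S-ethyl thioester, keeps the malonic half-thioester protonated so that decarboxylation through the carboxylate is held back, and touches no bond at the quaternary centre.

Step 7
Reactants: 16 (2S)-3-(ethylsulfanyl)-2-hydroxy-2-methyl-3-oxopropanoic acid
Product: 18 (2R)-2-(butanoyloxy)-3-(ethylsulfanyl)-2-methyl-3-oxopropanoyl chloride, via butanoyloxy acid 17 (not isolated)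
Conditions: PrCOCl (neat), 45 °C; evaporation; then (COCl)2, cat. DMF, CH2Cl2, 0 °C → rt
Reagents that add atoms: butanoyl chloride CCCC(=O)Cl; oxalyl chloride O=C(Cl)C(=O)Cl
Why: O-acylation of the tertiary alcohol by neat acyl chloride and DMF-catalysed (Vilsmeier-type) chlorination of the acid, the sequence used for 2-acetoxyisobutyryl chloride, give a malonyl unit with two arms of very different reactivity, and only the descriptor changes (CIP priority) because no bond at the stereocentre is touched.

Step 8
Reactants: 10 2-[3-(tert-butyldimethylsilyloxy)propyl]-3-methoxy-4-[(methoxymethoxy)methylidene]-4H-pyran; 18 (2R)-2-(butanoyloxy)-3-(ethylsulfanyl)-2-methyl-3-oxopropanoyl chloride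
Product: 20 (7R)-3-[3-(tert-butyldimethylsilyloxy)propyl]-4-methoxy-5-(methoxymethoxy)-7-methyl-6,8-dioxo-7,8-dihydro-6H-isochromen-7-yl butanoate, via C5-acylated pyran 19 (not isolated)
Conditions: 2,6-di-tert-butyl-4-methylpyridine, CH2Cl2, −78 → −20 °C; then (CuOTf)2·PhMe (excess), −20 °C → rt, same flask, no work-up
Reagents that add atoms: none
Why: Proposed new method: O2 of ring A feeds electron density to exocyclic C5 and to ring carbon C8a of 10, so C5 attacks the acid chloride arm of 18, ring A becomes a pyrylium ion and the hindered base removes the C5 proton to give 19 (C5–C6 bond); CuOTf then binds the soft thioester sulfur, C8a attacks that carbonyl, CuSEt leaves and loss of the C8a proton restores the C1=C8a enol ether (C8–C8a bond). The closest known reaction types are the C-acylation of pyrylium anhydrobases (4-methylidene-4H-pyrans) by acyl chlorides, the CuOTf-promoted Friedel–Crafts acylation with thio- and selenoesters and the [3+3] cyclocondensation of malonyl dihalides with 1,3-dinucleophiles, but their union on a 4-(alkoxymethylidene)pyran has not been shown. Ring B closes in the 6-(enolexo)-exo-trig mode after rotation about the push–pull C4a=C5 bond, which should have a low barrier. No stereocentre is made: quaternary C7 is carried in from 18, cannot epimerise, and becomes R in 20 only because the former lactic acid carbonyl ends on C5 and the thioester carbonyl on C8a. This pairing needs acid chloride far above thioester and C5 far above C8a in reactivity, which the metal-free first phase and the aromatisation gained only by attack at C5 should secure, and it is the reason why CuOTf is added only when 10 is consumed. Within 19 closure should go to C8a and not to C4, the other β-carbon of the dienol ether, because C4 carries the methoxy group, would become quaternary and has no proton to lose.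

Step 9
Reactants: 20 (7R)-3-[3-(tert-butyldimethylsilyloxy)propyl]-4-methoxy-5-(methoxymethoxy)-7-methyl-6,8-dioxo-7,8-dihydro-6H-isochromen-7-yl butanoate
Product: 21 (7R)-5-hydroxy-3-(3-hydroxypropyl)-4-methoxy-7-methyl-6,8-dioxo-7,8-dihydro-6H-isochromen-7-yl butanoate (target)
Conditions: 2 M aq HCl, THF, rt
Reagents that add atoms: none
Why: Acid hydrolysis should cleave the primary silyl ether and the MOM acetal of the acidic C5 enol together, while the tertiary butanoate, the C4 methyl enol ether of the electron-poor chromophore and the non-epimerisable C7 are left alone.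

Compound list
1 | maltol (3-hydroxy-2-methyl-4H-pyran-4-one) | CC1=C(O)C(=O)C=CO1 | starting material
2 | 3-methoxy-2-methyl-4H-pyran-4-one | CC1=C(OC)C(=O)C=CO1 | intermediate
3 | tert-butyl(2-iodoethoxy)dimethylsilane | CC(C)(C)[Si](C)(C)OCCI | starting material
4 | lithium 3-methoxy-2-methylidene-2H-pyran-4-olate (dienolate of 2) | [Li+].C=C1OC=CC([O-])=C1OC | intermediate (not isolated)
5 | 2-[3-(tert-butyldimethylsilyloxy)propyl]-3-methoxy-4H-pyran-4-one | CC(C)(C)[Si](C)(C)OCCCC1=C(OC)C(=O)C=CO1 | intermediate
6 | tributyl[(methoxymethoxy)methyl]stannane | CCCC[Sn](CCCC)(CCCC)COCOC | starting material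
7 | (methoxymethoxy)methyllithium | [Li]COCOC | intermediate (not isolated)
8 | lithium 2-[3-(tert-butyldimethylsilyloxy)propyl]-3-methoxy-4-[(methoxymethoxy)methyl]-4H-pyran-4-olate (racemic) | [Li+].[O-]C1(COCOC)C=COC(CCCO[Si](C)(C)C(C)(C)C)=C1OC | intermediate (not isolated)
9 | 2-[3-(tert-butyldimethylsilyloxy)propyl]-3-methoxy-4-[(methoxymethoxy)methyl]-4H-pyran-4-yl acetate (racemic) | CC(=O)OC1(COCOC)C=COC(CCCO[Si](C)(C)C(C)(C)C)=C1OC | intermediate (not isolated)
10 | 2-[3-(tert-butyldimethylsilyloxy)propyl]-3-methoxy-4-[(methoxymethoxy)methylidene]-4H-pyran (E/Z mixture) | COCOC=C1C=COC(CCCO[Si](C)(C)C(C)(C)C)=C1OC | intermediate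
11 | (S)-lactic acid | C[C@H](O)C(=O)O | starting material
12 | pivalaldehyde | CC(C)(C)C=O | starting material
13 | (2S,5S)-2-tert-butyl-5-methyl-1,3-dioxolan-4-one (cis) | C[C@@H]1O[C@H](C(C)(C)C)OC1=O | intermediate
14 | lithium (2S)-2-tert-butyl-5-methyl-1,3-dioxol-4-olate (enolate of 13) | [Li+].CC1=C([O-])O[C@@H](C(C)(C)C)O1 | intermediate (not isolated)
15 | S-ethyl (2S,4S)-2-tert-butyl-4-methyl-5-oxo-1,3-dioxolane-4-carbothioate (thioester trans to tert-butyl) | C[C@]1(C(=O)SCC)O[C@H](C(C)(C)C)OC1=O | intermediate
16 | (2S)-3-(ethylsulfanyl)-2-hydroxy-2-methyl-3-oxopropanoic acid | C[C@](C(=O)O)(C(=O)SCC)O | intermediate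
17 | (2S)-2-(butanoyloxy)-3-(ethylsulfanyl)-2-methyl-3-oxopropanoic acid | C[C@](C(=O)O)(C(=O)SCC)OC(=O)CCC | intermediate (not isolated)
18 | (2R)-2-(butanoyloxy)-3-(ethylsulfanyl)-2-methyl-3-oxopropanoyl chloride | C[C@](C(=O)Cl)(C(=O)SCC)OC(=O)CCC | intermediate
19 | S-ethyl (2S)-2-(butanoyloxy)-4-{2-[3-(tert-butyldimethylsilyloxy)propyl]-3-methoxy-4H-pyran-4-ylidene}-4-(methoxymethoxy)-2-methyl-3-oxobutanethioate (E/Z mixture) | CCCC(=O)O[C@](C)(C(=O)SCC)C(=O)C(OCOC)=C1C=COC(CCCO[Si](C)(C)C(C)(C)C)=C1OC | intermediate (not isolated)
20 | (7R)-3-[3-(tert-butyldimethylsilyloxy)propyl]-4-methoxy-5-(methoxymethoxy)-7-methyl-6,8-dioxo-7,8-dihydro-6H-isochromen-7-yl butanoate | CCCC(=O)O[C@]1(C)C(=O)C2=COC(CCCO[Si](C)(C)C(C)(C)C)=C(OC)C2=C(OCOC)C1=O | intermediate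
21 | (7R)-5-hydroxy-3-(3-hydroxypropyl)-4-methoxy-7-methyl-6,8-dioxo-7,8-dihydro-6H-isochromen-7-yl butanoate | CCCC(=O)O[C@]1(C)C(=O)C2=COC(CCCO)=C(OC)C2=C(O)C1=O | target

Total step count: 9. Longest linear sequence: 6 (steps 4 to 9, from (S)-lactic acid). The pyran branch (steps 1, 2, 3, 8, 9) has 5.

Steps most likely to fail

Step 8 (Proposed new method). The second acylation may stall, because conjugation of ring A with the new C6 carbonyl lowers the nucleophilicity of C8a. Activation of the thioester before C5 acylation is complete would cross the pairing of the arms and erode the enantiomeric purity. The fallback sets out from 19, isolated after the metal-free first phase. NIS (MeCN, 0 °C) should iodinate the β-carbon of the ring enol ether, as known for 4-pyranones and glycals, to give the C8a iodide F1. Zn dust and LiCl (THF) insert to give the alkenylzinc iodide F2. Catalytic PdCl2(PPh3)2 then closes ring B by an intramolecular Fukuyama coupling with the thioester. The route is rejoined at 20.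

Step 3. The strongly basic organolithium may abstract the acidic CH2 proton next to C2 of the pyranone or attack C6 with ring opening. The ionisation of the acetate may also place the double bond poorly or degrade the electron-rich product. The fallback sets out from 5. Diethyl (hydroxymethyl)phosphonate is converted with MOMCl and iPr2NEt into diethyl [(methoxymethoxy)methyl]phosphonate F3. Its lithium salt (LiN(iPr)2, THF, −78 °C) adds reversibly to 5 to give the β-oxidophosphonate F4. On warming, F4 should lose lithium diethyl phosphate in a Horner–Wadsworth–Emmons-type enol ether synthesis. This fixes the position of the double bond without a free pyrylium stage, and the route is rejoined at 10.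

Step 2. Substitution on the β-silyloxy iodide is slow, so elimination of the iodide, proton exchange and double alkylation may take over. The fallback sets out from 2. Dienolate 4 is alkylated with the far more reactive allyl bromide to give 2-(but-3-en-1-yl)-3-methoxy-4H-pyran-4-one F5. Ozonolysis of the isolated terminal alkene (O3, CH2Cl2/MeOH, −78 °C) gives 3-(3-methoxy-4-oxo-4H-pyran-2-yl)propanal F6. NaBH4 reduces it in the same flask to 2-(3-hydroxypropyl)-3-methoxy-4H-pyran-4-one F7. Silylation (TBSCl, imidazole, DMF) rejoins the route at 5.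

Further compounds
F1 | step 8 | S-ethyl (2S)-2-(butanoyloxy)-4-{2-[3-(tert-butyldimethylsilyloxy)propyl]-5-iodo-3-methoxy-4H-pyran-4-ylidene}-4-(methoxymethoxy)-2-methyl-3-oxobutanethioate | CCCC(=O)O[C@](C)(C(=O)SCC)C(=O)C(OCOC)=C1C(I)=COC(CCCO[Si](C)(C)C(C)(C)C)=C1OC
F2 | step 8 | alkenylzinc iodide derived from F1 (ZnI in place of I at C8a) | CCCC(=O)O[C@](C)(C(=O)SCC)C(=O)C(OCOC)=C1C([Zn]I)=COC(CCCO[Si](C)(C)C(C)(C)C)=C1OC
F3 | step 3 | diethyl [(methoxymethoxy)methyl]phosphonate | CCOP(=O)(COCOC)OCC
F4 | step 3 | lithium β-oxidophosphonate from lithiated F3 and 5 (mixture of diastereomers) | [Li+].CCOP(=O)(OCC)C(OCOC)C1([O-])C=COC(CCCO[Si](C)(C)C(C)(C)C)=C1OC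
F5 | step 2 | 2-(but-3-en-1-yl)-3-methoxy-4H-pyran-4-one | C=CCCC1=C(OC)C(=O)C=CO1
F6 | step 2 | 3-(3-methoxy-4-oxo-4H-pyran-2-yl)propanal | O=CCCC1=C(OC)C(=O)C=CO1
F7 | step 2 | 2-(3-hydroxypropyl)-3-methoxy-4H-pyran-4-one | OCCCC1=C(OC)C(=O)C=CO1
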